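The route rests on disconnecting the C3=C4 double bond of a 3-acyloxy-2H-chromene. C3 and C4 are neighbouring ring C carbons: C4 is bonded to ring A, and C3 carries the ester oxygen and sits beside the stereogenic C2. A vinyl group on ring A and an enol 3-O-methylgallate on the C2 carbon can therefore be joined by ring-closing metathesis, which in one operation closes ring C with the complete ester in place and without touching C2. The precursor is an (R)-configured benzylic aryl ether whose ring A bears an ortho vinyl group and whose benzylic carbon bears ring B and a 1-acyloxyvinyl group. Hydrogen addition opposite ring B, then debenzylation, finish the synthesis.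

Key step: step 7

Assumption: the (R,R) antipode of Ph-pybox is taken to give the (S)-ether 7 in step 3; should a test run show the opposite sense, the (S,S) ligand is used and nothing else changes.

Step 1
Reactants: 1 2,4,6-trihydroxybenzaldehyde
Product: 2 2,4-bis(benzyloxy)-6-hydroxybenzaldehyde
Conditions: BnBr (2.1 equiv), K2CO3 (2.2 equiv), DMF, 0 °C to rt
Reagents that add atoms: benzyl bromide, BrCc1ccccc1
Why: Williamson etherification in which the para hydroxyl and one ortho hydroxyl react, while the last ortho hydroxyl is held in a hydrogen bond to the formyl group and is left free when the amount of benzyl bromide is limited.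

Step 2
Reactants: 3 3,4,5-tris(benzyloxy)benzaldehyde; 4 ethynylmagnesium bromide
Product: 6 rac-1-[3,4,5-tris(benzyloxy)phenyl]prop-2-yn-1-yl acetate, via bromomagnesium 1-[3,4,5-tris(benzyloxy)phenyl]prop-2-yn-1-olate 5 (not isolated)
Conditions: 4 (1.3 equiv), THF, 0 °C; then Ac2O (2.5 equiv), 0 °C to rt
Reagents that add atoms: acetic anhydride, CC(=O)OC(C)=O
Why: Grignard 1,2-addition to the aldehyde followed by O-acetylation of the magnesium alkoxide in the same flask; the acetate is racemic on purpose, because its stereocenter is erased and set anew in step 3.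

Step 3
Reactants: 6 rac-1-[3,4,5-tris(benzyloxy)phenyl]prop-2-yn-1-yl acetate; 2 2,4-bis(benzyloxy)-6-hydroxybenzaldehyde
Product: 7 2,4-bis(benzyloxy)-6-{[(1S)-1-[3,4,5-tris(benzyloxy)phenyl]prop-2-yn-1-yl]oxy}benzaldehyde
Conditions: (CuOTf)2·C6H6 (2.5 mol%), (R,R)-Ph-pybox (10 mol%), iPr2NEt (1.2 equiv), THF, −10 °C
Reagents that add atoms: none
Why: Copper-catalysed asymmetric propargylic etherification: the monovalent copper acetylide of 6 loses acetate to give a copper allenylidene, so both enantiomers of 6 converge, and the phenoxide of 2 adds to the γ-carbon on the face left open by the pybox ligand, which sets the future C2 as S in 7; the formyl group keeps ring A electron-poor enough to disfavour Friedel–Crafts C-propargylation, the usual side path of 3,5-dialkoxyphenols, and THF is used so that no alcohol solvent competes.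

Step 4
Reactants: 7 2,4-bis(benzyloxy)-6-{[(1S)-1-[3,4,5-tris(benzyloxy)phenyl]prop-2-yn-1-yl]oxy}benzaldehyde
Product: 8 1,5-bis(benzyloxy)-2-ethenyl-3-{[(1S)-1-[3,4,5-tris(benzyloxy)phenyl]prop-2-yn-1-yl]oxy}benzene
Conditions: Ph3PCH3Br (1.5 equiv), NaN(SiMe3)2 (1.4 equiv), THF, 0 °C; then 7, −78 °C to rt
Reagents that add atoms: methyltriphenylphosphonium bromide, C[P+](c1ccccc1)(c1ccccc1)c1ccccc1.[Br-]
Why: Wittig methylenation of the aryl aldehyde gives the ring A vinyl group; the ylide is made with a slight deficit of base, so nothing basic enough remains to isomerise the propargyl ether to an allene or to disturb the stereocenter.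

Step 5
Reactants: 9 3-O-methylgallic acid
Product: 12 3,4-bis(benzyloxy)-5-methoxybenzoic acid, via benzyl 3,4-bis(benzyloxy)-5-methoxybenzoate 10 (not isolated), via sodium 3,4-bis(benzyloxy)-5-methoxybenzoate 11 (not isolated)
Conditions: BnBr (3.3 equiv), K2CO3 (3.5 equiv), DMF, 60 °C; then 4 M NaOH, MeOH, 70 °C; then HCl to pH 2
Reagents that add atoms: benzyl bromide, BrCc1ccccc1; sodium hydroxide, [Na+].[OH-]
Why: Williamson etherification of both phenols together with O-alkylation of the carboxylate, then saponification of the benzyl ester alone, since aryl benzyl ethers are inert to hydroxide.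

Step 6
Reactants: 8 1,5-bis(benzyloxy)-2-ethenyl-3-{[(1S)-1-[3,4,5-tris(benzyloxy)phenyl]prop-2-yn-1-yl]oxy}benzene; 12 3,4-bis(benzyloxy)-5-methoxybenzoic acid
Product: 13 (3R)-3-[3,5-bis(benzyloxy)-2-ethenylphenoxy]-3-[3,4,5-tris(benzyloxy)phenyl]prop-1-en-2-yl 3,4-bis(benzyloxy)-5-methoxybenzoate
Conditions: [RuCl2(p-cymene)]2 (2 mol%), P(2-furyl)3 (4 mol%), Na2CO3 (8 mol%), 12 (1.3 equiv), toluene, 50 °C
Reagents that add atoms: none
Why: Ruthenium-catalysed Markovnikov hydro-acyloxylation of a terminal alkyne places the carboxylate on the internal carbon and gives the 1,1-disubstituted enol ester; a divalent ruthenium catalyst is chosen over a cationic gold one because gold would also trigger hydroarylation of the alkyne by the electron-rich ring A and enyne cyclisation with the vinyl group; the stereocenter is untouched, and its descriptor changes from S to R only because the enol ester carbon now outranks ring B.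

Step 7
Reactants: 13 (3R)-3-[3,5-bis(benzyloxy)-2-ethenylphenoxy]-3-[3,4,5-tris(benzyloxy)phenyl]prop-1-en-2-yl 3,4-bis(benzyloxy)-5-methoxybenzoate
Product: 14 (2R)-5,7-bis(benzyloxy)-2-[3,4,5-tris(benzyloxy)phenyl]-2H-chromen-3-yl 3,4-bis(benzyloxy)-5-methoxybenzoate
Conditions: second-generation Grubbs catalyst RuCl2(H2IMes)(PCy3)(=CHPh) (10 mol%), 1,4-benzoquinone (20 mol%), toluene (5 mM), 60 °C, argon purge, protected from light
Reagents that add atoms: none
Why: The ruthenium benzylidene first exchanges with the terminal vinyl group on ring A; the resulting ring A alkylidene adds across the 1,1-disubstituted enol ester alkene to form a ruthenacyclobutane, and cycloreversion gives the C3=C4 bond and a ruthenium methylidene, with ethene as the only co-product. The closest known reaction type is ring-closing metathesis of 2-vinylaryl allyl ethers and of enol ethers or enol esters to 2H-chromenes. Ring C (O1–C2–C3–C4–C4a–C8a) is closed as a six-membered ring by joining C3 to C4, both alkene carbons ending up inside the ring. No stereocenter is formed, and C2 lies outside the reacting atoms and keeps its R configuration. The selectivity needed is closure without migration of the new double bond to C2=C3 (which would erase C2) and without intermolecular metathesis; high dilution, removal of ethene, 1,4-benzoquinone as a trap for ruthenium hydrides and a short reaction time in the dark are meant to secure this, helped by the low cross-metathesis reactivity of the enol ester alkene.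

Step 8
Reactants: 14 (2R)-5,7-bis(benzyloxy)-2-[3,4,5-tris(benzyloxy)phenyl]-2H-chromen-3-yl 3,4-bis(benzyloxy)-5-methoxybenzoate
Product: 15 (2R,3R)-5,7-bis(benzyloxy)-2-[3,4,5-tris(benzyloxy)phenyl]-3,4-dihydro-2H-chromen-3-yl 3,4-bis(benzyloxy)-5-methoxybenzoate
Conditions: [Ir(cod)(PCy3)(py)]PF6 (5 mol%), H2 (1 atm), CH2Cl2, rt
Reagents that add atoms: none
Why: Homogeneous iridium-catalysed hydrogenation of the trisubstituted enol ester delivers both hydrogens to the face of C3=C4 opposite the ring B aryl group, which sits pseudo-axial on C2 to avoid the C3 ester, so C3 becomes R with the ester cis to ring B; this catalyst cleaves neither the benzyl ethers nor the allylic and benzylic C2–O1 bond.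

Step 9
Reactants: 15 (2R,3R)-5,7-bis(benzyloxy)-2-[3,4,5-tris(benzyloxy)phenyl]-3,4-dihydro-2H-chromen-3-yl 3,4-bis(benzyloxy)-5-methoxybenzoate
Product: 16 (−)-epigallocatechin 3-(3-methyl-gallate), (2R,3R)-5,7-dihydroxy-2-(3,4,5-trihydroxyphenyl)-3,4-dihydro-2H-chromen-3-yl 3,4-dihydroxy-5-methoxybenzoate
Conditions: H2 (1 atm), Pd(OH)2 on carbon, THF/MeOH (1:1), rt; filtration under argon
Reagents that add atoms: none
Why: Hydrogenolysis of the seven benzyl ethers under neutral conditions leaves the aryl ester, the C2–O1 bond and both stereocenters untouched, as is usual for benzyl-protected catechin gallates.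

Compound list
1 | 2,4,6-trihydroxybenzaldehyde | O=Cc1c(O)cc(O)cc1O | starting material
2 | 2,4-bis(benzyloxy)-6-hydroxybenzaldehyde | O=Cc1c(O)cc(OCc2ccccc2)cc1OCc1ccccc1 | intermediate
3 | 3,4,5-tris(benzyloxy)benzaldehyde | O=Cc1cc(OCc2ccccc2)c(OCc2ccccc2)c(OCc2ccccc2)c1 | starting material
4 | ethynylmagnesium bromide | C#C[Mg]Br | starting material
5 | bromomagnesium 1-[3,4,5-tris(benzyloxy)phenyl]prop-2-yn-1-olate (racemic) | C#CC(O[Mg]Br)c1cc(OCc2ccccc2)c(OCc2ccccc2)c(OCc2ccccc2)c1 | intermediate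
6 | rac-1-[3,4,5-tris(benzyloxy)phenyl]prop-2-yn-1-yl acetate | C#CC(OC(C)=O)c1cc(OCc2ccccc2)c(OCc2ccccc2)c(OCc2ccccc2)c1 | intermediate
7 | 2,4-bis(benzyloxy)-6-{[(1S)-1-[3,4,5-tris(benzyloxy)phenyl]prop-2-yn-1-yl]oxy}benzaldehyde | C#C[C@H](Oc1cc(OCc2ccccc2)cc(OCc2ccccc2)c1C=O)c1cc(OCc2ccccc2)c(OCc2ccccc2)c(OCc2ccccc2)c1 | intermediate
8 | 1,5-bis(benzyloxy)-2-ethenyl-3-{[(1S)-1-[3,4,5-tris(benzyloxy)phenyl]prop-2-yn-1-yl]oxy}benzene | C#C[C@H](Oc1cc(OCc2ccccc2)cc(OCc2ccccc2)c1C=C)c1cc(OCc2ccccc2)c(OCc2ccccc2)c(OCc2ccccc2)c1 | intermediate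
9 | 3-O-methylgallic acid (3,4-dihydroxy-5-methoxybenzoic acid) | COc1cc(C(=O)O)cc(O)c1O | starting material
10 | benzyl 3,4-bis(benzyloxy)-5-methoxybenzoate | COc1cc(C(=O)OCc2ccccc2)cc(OCc2ccccc2)c1OCc1ccccc1 | intermediate
11 | sodium 3,4-bis(benzyloxy)-5-methoxybenzoate | COc1cc(C(=O)[O-])cc(OCc2ccccc2)c1OCc1ccccc1.[Na+] | intermediate
12 | 3,4-bis(benzyloxy)-5-methoxybenzoic acid | COc1cc(C(=O)O)cc(OCc2ccccc2)c1OCc1ccccc1 | intermediate
13 | (3R)-3-[3,5-bis(benzyloxy)-2-ethenylphenoxy]-3-[3,4,5-tris(benzyloxy)phenyl]prop-1-en-2-yl 3,4-bis(benzyloxy)-5-methoxybenzoate | C=C(OC(=O)c1cc(OC)c(OCc2ccccc2)c(OCc2ccccc2)c1)[C@H](Oc1cc(OCc2ccccc2)cc(OCc2ccccc2)c1C=C)c1cc(OCc2ccccc2)c(OCc2ccccc2)c(OCc2ccccc2)c1 | intermediate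
14 | (2R)-5,7-bis(benzyloxy)-2-[3,4,5-tris(benzyloxy)phenyl]-2H-chromen-3-yl 3,4-bis(benzyloxy)-5-methoxybenzoate | C1=C(OC(=O)c2cc(OC)c(OCc3ccccc3)c(OCc3ccccc3)c2)[C@@H](c2cc(OCc3ccccc3)c(OCc3ccccc3)c(OCc3ccccc3)c2)Oc2cc(OCc3ccccc3)cc(OCc3ccccc3)c12 | intermediate
15 | (2R,3R)-5,7-bis(benzyloxy)-2-[3,4,5-tris(benzyloxy)phenyl]-3,4-dihydro-2H-chromen-3-yl 3,4-bis(benzyloxy)-5-methoxybenzoate | COc1cc(C(=O)O[C@@H]2Cc3c(OCc4ccccc4)cc(OCc4ccccc4)cc3O[C@@H]2c2cc(OCc3ccccc3)c(OCc3ccccc3)c(OCc3ccccc3)c2)cc(OCc2ccccc2)c1OCc1ccccc1 | intermediate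
16 | (−)-epigallocatechin 3-(3-methyl-gallate), (2R,3R)-5,7-dihydroxy-2-(3,4,5-trihydroxyphenyl)-3,4-dihydro-2H-chromen-3-yl 3,4-dihydroxy-5-methoxybenzoate | COc1cc(C(=O)O[C@@H]2Cc3c(O)cc(O)cc3O[C@@H]2c2cc(O)c(O)c(O)c2)cc(O)c1O | target

Total step count: 9.
Longest linear sequence: 7 steps (steps 2, 3, 4, 6, 7, 8 and 9 from aldehyde 3; the same length from 1 through step 1).

Steps most likely to fail

Step 7. The ruthenium alkylidene on ring A may decompose before it engages the hindered 1,1-disubstituted enol ester, so that closure stalls. Ruthenium hydrides may also move the new double bond to C2=C3 and erase C2. The fallback sets out from 8 and comes back to the route at 15; it closes ring C first and brings in the C3 oxygen afterwards. Semi-hydrogenation of the alkyne of 8 (H2, Pd/CaCO3 poisoned with Pb(OAc)2, quinoline, EtOAc) should give 1,5-bis(benzyloxy)-2-ethenyl-3-{[(1S)-1-[3,4,5-tris(benzyloxy)phenyl]prop-2-en-1-yl]oxy}benzene F1. Ring-closing metathesis of this unhindered diene with RuCl2(H2IMes)(PCy3)(=CHPh) should give (2S)-5,7-bis(benzyloxy)-2-[3,4,5-tris(benzyloxy)phenyl]-2H-chromene F2, whose descriptor differs only because C3 carries no oxygen. Hydroboration–oxidation (BH3·SMe2, THF; then NaOH, H2O2) anti to ring B should give the trans alcohol (2R,3S)-5,7-bis(benzyloxy)-2-[3,4,5-tris(benzyloxy)phenyl]-3,4-dihydro-2H-chromen-3-ol F3. Oxidation with Dess–Martin periodinane should give (2R)-5,7-bis(benzyloxy)-2-[3,4,5-tris(benzyloxy)phenyl]-2H-chromen-3(4H)-one F4. Reduction with LiBH(s-Bu)3 at −78 °C from the face opposite ring B should give the cis alcohol (2R,3R)-5,7-bis(benzyloxy)-2-[3,4,5-tris(benzyloxy)phenyl]-3,4-dihydro-2H-chromen-3-ol F5. Steglich esterification of this alcohol with acid 12 (EDC·HCl, DMAP, CH2Cl2) gives 15.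

Step 3. A ring carbon of the phenol may attack the copper allenylidene in place of the oxygen, or the enantiomeric purity may fall through reversible ionisation of the aryl ether. The fallback sets out from 6 and comes back at 7; it forms the C–O bond by SN2 inversion. Enantioselective alcoholysis of racemic 6 with immobilised Candida antarctica lipase B and n-butanol in MTBE, following the usual enantiopreference of lipases for secondary alcohols, should free (1R)-1-[3,4,5-tris(benzyloxy)phenyl]prop-2-yn-1-ol F6. The (S)-enantiomer of 6 stays unchanged, so at most half of the material is used. Mitsunobu reaction of F6 with phenol 2 (PPh3, DIAD, toluene, 0 °C) should then give 7 with inversion.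

Step 6. The carboxylate may add to the terminal carbon through a ruthenium vinylidene and give the anti-Markovnikov enol ester, or addition beside the crowded benzylic carbon may be too slow. The fallback sets out from 8 and comes back at 13; it makes the C3–O bond by oxidative copper coupling. α-Selective copper-catalysed protoboration of the alkyne of 8 (chloro[1,3-dimesitylimidazolidin-2-ylidene]copper, (SIMes)CuCl, NaOt-Bu, B2pin2, MeOH, THF, −20 °C) should give 2-{(3S)-3-[3,5-bis(benzyloxy)-2-ethenylphenoxy]-3-[3,4,5-tris(benzyloxy)phenyl]prop-1-en-2-yl}-4,4,5,5-tetramethyl-1,3,2-dioxaborolane F7. KHF2 in MeOH/H2O should convert it into potassium {(3S)-3-[3,5-bis(benzyloxy)-2-ethenylphenoxy]-3-[3,4,5-tris(benzyloxy)phenyl]prop-1-en-2-yl}trifluoroborate F8. Chan–Lam-type coupling of F8 with acid 12 (Cu(OAc)2, DMAP, 4 Å molecular sieves, O2, CH2Cl2, rt) should give 13.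

Further compounds
F1 | step 7 | 1,5-bis(benzyloxy)-2-ethenyl-3-{[(1S)-1-[3,4,5-tris(benzyloxy)phenyl]prop-2-en-1-yl]oxy}benzene | C=C[C@H](Oc1cc(OCc2ccccc2)cc(OCc2ccccc2)c1C=C)c1cc(OCc2ccccc2)c(OCc2ccccc2)c(OCc2ccccc2)c1
F2 | step 7 | (2S)-5,7-bis(benzyloxy)-2-[3,4,5-tris(benzyloxy)phenyl]-2H-chromene | C1=C[C@@H](c2cc(OCc3ccccc3)c(OCc3ccccc3)c(OCc3ccccc3)c2)Oc2cc(OCc3ccccc3)cc(OCc3ccccc3)c12
F3 | step 7 | (2R,3S)-5,7-bis(benzyloxy)-2-[3,4,5-tris(benzyloxy)phenyl]-3,4-dihydro-2H-chromen-3-ol | O[C@H]1Cc2c(OCc3ccccc3)cc(OCc3ccccc3)cc2O[C@@H]1c1cc(OCc2ccccc2)c(OCc2ccccc2)c(OCc2ccccc2)c1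
F4 | step 7 | (2R)-5,7-bis(benzyloxy)-2-[3,4,5-tris(benzyloxy)phenyl]-2H-chromen-3(4H)-one | O=C1Cc2c(OCc3ccccc3)cc(OCc3ccccc3)cc2O[C@@H]1c1cc(OCc2ccccc2)c(OCc2ccccc2)c(OCc2ccccc2)c1
F5 | step 7 | (2R,3R)-5,7-bis(benzyloxy)-2-[3,4,5-tris(benzyloxy)phenyl]-3,4-dihydro-2H-chromen-3-ol | O[C@@H]1Cc2c(OCc3ccccc3)cc(OCc3ccccc3)cc2O[C@@H]1c1cc(OCc2ccccc2)c(OCc2ccccc2)c(OCc2ccccc2)c1
F6 | step 3 | (1R)-1-[3,4,5-tris(benzyloxy)phenyl]prop-2-yn-1-ol | C#C[C@@H](O)c1cc(OCc2ccccc2)c(OCc2ccccc2)c(OCc2ccccc2)c1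
F7 | step 6 | 2-{(3S)-3-[3,5-bis(benzyloxy)-2-ethenylphenoxy]-3-[3,4,5-tris(benzyloxy)phenyl]prop-1-en-2-yl}-4,4,5,5-tetramethyl-1,3,2-dioxaborolane | C=C(B1OC(C)(C)C(C)(C)O1)[C@H](Oc1cc(OCc2ccccc2)cc(OCc2ccccc2)c1C=C)c1cc(OCc2ccccc2)c(OCc2ccccc2)c(OCc2ccccc2)c1
F8 | step 6 | potassium {(3S)-3-[3,5-bis(benzyloxy)-2-ethenylphenoxy]-3-[3,4,5-tris(benzyloxy)phenyl]prop-1-en-2-yl}trifluoroborate | C=C([B-](F)(F)F)[C@H](Oc1cc(OCc2ccccc2)cc(OCc2ccccc2)c1C=C)c1cc(OCc2ccccc2)c(OCc2ccccc2)c(OCc2ccccc2)c1.[K+]
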